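**Plan**
1. Retrosynthetic cuts: the methyl ester C–O bond last; then the ring-A bond between the alkylidene carbon (C2 of the octalin) and its neighbour C3, which opens ring A to an internal alkyne plus a vinyl group on the ring-B alkene; then the propargylic C(sp)–CH2 bond of the side chain, giving a ring-B dienyne (fragment 1) and a 1,2-dioxane triflate (fragment 2).
2. Enabling feature: the exocyclic C=C sits on a ring-A carbon whose two CH2 arms (C1, allylic to the C4a=C8a alkene, and C3, homoallylic to it) are nearly alike, so no olefination can set its geometry. A triple bond that already carries C1 and the side chain, with boron on C3, makes the (Z) geometry the outcome of a syn C–H addition.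
3. Forward order: ring B is bought as 2,2-dimethylcyclohexanone (propargylation, enol triflate, vinylation); the dioxane is built from geraniol; acetylide alkylation joins the fragments; ring A is closed in the penultimate step; ester hydrolysis ends the route.
4. Stereochemistry: the quaternary peroxy carbon comes from Sharpless epoxidation (inverted once in the oxetane perhydrolysis); the two adjacent CH centers come from Brown anti-crotylation (the carbinol inverted in the peroxide ring closure); the alkene geometry comes from syn-hydropalladation and stereoretentive reductive elimination.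

Key step: step 17

Remark: a saturated 1,2-dioxane is assumed to survive a lithium acetylide at −78 °C, 9-BBN at room temperature and zerovalent palladium, by analogy with dialkyl peroxides that are carried through palladium/copper couplings and borane reductions.

**Route**

Step 1
Reactants: 1 geraniol
Product: 2 [(2S,3S)-3-methyl-3-(4-methylpent-3-en-1-yl)oxiran-2-yl]methanol
Conditions: Ti(OiPr)4 (cat.), L-(+)-diethyl tartrate (cat.), t-BuOOH, 4 Å MS, CH2Cl2, −20 °C
Reagents that add atoms: tert-butyl hydroperoxide, CC(C)(C)OO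
Why: Sharpless asymmetric epoxidation is selective for the allylic alcohol over the isolated trisubstituted alkene and, with the L-(+)-tartrate, should deliver oxygen to the face that gives the (2S,3S)-epoxide, which fixes the carbon that becomes the quaternary peroxy center.

Step 2
Reactants: 2 [(2S,3S)-3-methyl-3-(4-methylpent-3-en-1-yl)oxiran-2-yl]methanol
Product: 3 (3S)-3,7-dimethyloct-6-ene-1,3-diol
Conditions: NaAlH2(OCH2CH2OMe)2, THF, 0 °C
Reagents that add atoms: none
Why: Regioselective reductive opening of a 2,3-epoxy alcohol, in which the alkoxy-bound aluminate delivers hydride intramolecularly to C2, should give the 1,3-diol and leave the tertiary C–O bond and its stereocenter untouched.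

Step 3
Reactants: 3 (3S)-3,7-dimethyloct-6-ene-1,3-diol
Product: 5 (2S)-2-methyl-2-(4-methylpent-3-en-1-yl)oxetane, via primary tosylate 4 (not isolated)
Conditions: n-BuLi (1 equiv), THF, 0 °C; TsCl; then n-BuLi (1 equiv), 0 to 60 °C
Reagents that add atoms: none
Why: Selective sulfonylation of the primary alkoxide followed by 4-exo-tet Williamson etherification by the tertiary alkoxide closes the oxetane without breaking a bond to the stereocenter.

Step 4
Reactants: 5 (2S)-2-methyl-2-(4-methylpent-3-en-1-yl)oxetane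
Product: 6 3-[(2S)-2-methyloxetan-2-yl]propanal
Conditions: O3, CH2Cl2, −78 °C; then Me2S
Reagents that add atoms: ozone, [O-][O+]=O
Why: Ozonolysis with reductive work-up cleaves the only alkene to the aldehyde and acetone, the oxetane being inert to ozone.

Step 5
Reactants: 6 3-[(2S)-2-methyloxetan-2-yl]propanal
Product: 7 (3R,4S)-3-methyl-6-[(2S)-2-methyloxetan-2-yl]hex-1-en-4-ol
Conditions: (E)-crotyl-B(Ipc)2 [trans-2-butene, KOtBu, n-BuLi, THF, −45 °C; (+)-Ipc2BOMe, −78 °C; BF3·OEt2 (1 equiv)], THF/Et2O, −78 °C; then NaOH, H2O2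
Reagents that add atoms: (E)-crotyldiisopinocampheylborane, made in the flask from trans-2-butene (C/C=C/C), C/C=C/CB([C@H]1C[C@H]2C[C@@H]([C@@H]1C)C2(C)C)[C@H]1C[C@H]2C[C@@H]([C@@H]1C)C2(C)C
Why: Brown asymmetric crotylboration through a closed chair transition state transfers the (E)-crotyl group to give the anti adduct, and the isopinocampheyl groups derived from (−)-α-pinene select the aldehyde face that sets the (3R,4S) configuration at both new stereocenters.

Step 6
Reactants: 7 (3R,4S)-3-methyl-6-[(2S)-2-methyloxetan-2-yl]hex-1-en-4-ol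
Product: 8 (3R,4S)-3-methyl-6-[(2S)-2-methyloxetan-2-yl]hex-1-en-4-yl methanesulfonate
Conditions: MsCl, Et3N, CH2Cl2, 0 °C
Reagents that add atoms: methanesulfonyl chloride, CS(=O)(=O)Cl
Why: Sulfonylation of the secondary alcohol with retention turns it into the leaving group for the later invertive C–O bond formation.

Step 7
Reactants: 8 (3R,4S)-3-methyl-6-[(2S)-2-methyloxetan-2-yl]hex-1-en-4-yl methanesulfonate
Product: 9 (3R,4S,7R)-7-hydroperoxy-9-hydroxy-3,7-dimethylnon-1-en-4-yl methanesulfonate
Conditions: H2O2 (anhydrous, in Et2O), Me3SiOTf (cat.), Et2O, −78 °C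
Reagents that add atoms: hydrogen peroxide, OO
Why: Lewis-acid-promoted perhydrolysis of a 2,2-disubstituted oxetane is known to place the hydroperoxide on the tertiary carbon with inversion (attack of H2O2 on the activated oxonium opposite to the leaving oxygen), which sets the quaternary peroxy stereocenter and frees the primary alcohol while the mesylate and the vinyl group stay inert.

Step 8
Reactants: 9 (3R,4S,7R)-7-hydroperoxy-9-hydroxy-3,7-dimethylnon-1-en-4-yl methanesulfonate
Product: 10 2-[(3R,6R)-6-[(2R)-but-3-en-2-yl]-3-methyl-1,2-dioxan-3-yl]ethan-1-ol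
Conditions: KOtBu (1 equiv), 18-crown-6, THF, 0 °C
Reagents that add atoms: none
Why: Intramolecular 6-exo-tet alkylation of the hydroperoxide anion, a weakly basic α-effect nucleophile, displaces the secondary mesylate with inversion (SN2), which closes the 1,2-dioxane and converts the anti crotylation array into the required configuration at the ring CH.

Step 9
Reactants: 10 2-[(3R,6R)-6-[(2R)-but-3-en-2-yl]-3-methyl-1,2-dioxan-3-yl]ethan-1-ol
Product: 12 (2S)-2-[(3R,6R)-6-(2-hydroxyethyl)-6-methyl-1,2-dioxan-3-yl]propanoic acid, via aldehyde 11 (not isolated)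
Conditions: O3, CH2Cl2, −78 °C; Me2S; then NaClO2, NaH2PO4, 2-methyl-2-butene, t-BuOH/H2O, 0 °C
Reagents that add atoms: ozone, [O-][O+]=O; sodium chlorite, [Na+].[O-]Cl=O
Why: Ozonolysis of the terminal vinyl group and Pinnick oxidation of the crude aldehyde under buffered, non-basic conditions unmask the carboxyl group without epimerizing the α-stereocenter or opening the β-peroxy carbonyl compound, dialkyl peroxides and primary alcohols being inert to ozone and chlorite.

Step 10
Reactants: 12 (2S)-2-[(3R,6R)-6-(2-hydroxyethyl)-6-methyl-1,2-dioxan-3-yl]propanoic acid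
Product: 13 methyl (2S)-2-[(3R,6R)-6-(2-hydroxyethyl)-6-methyl-1,2-dioxan-3-yl]propanoate
Conditions: Me3SiCHN2, MeOH/toluene, 0 °C
Reagents that add atoms: (trimethylsilyl)diazomethane, C[Si](C)(C)C=[N+]=[N-]
Why: Diazoalkane esterification under neutral conditions protects the acid as the methyl ester without touching the alcohol or the peroxide.

Step 11
Reactants: 13 methyl (2S)-2-[(3R,6R)-6-(2-hydroxyethyl)-6-methyl-1,2-dioxan-3-yl]propanoate
Product: 14 methyl (2S)-2-[(3R,6R)-6-methyl-6-[2-(trifluoromethanesulfonyloxy)ethyl]-1,2-dioxan-3-yl]propanoate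
Conditions: Tf2O, 2,6-lutidine, CH2Cl2, −78 °C
Reagents that add atoms: trifluoromethanesulfonic anhydride, O=S(=O)(OS(=O)(=O)C(F)(F)F)C(F)(F)F
Why: O-Sulfonylation of the primary alcohol with triflic anhydride and a hindered pyridine base at low temperature gives the primary triflate, the most reactive SN2 electrophile, which is filtered through silica and used at once.

Step 12
Reactants: 15 2,2-dimethylcyclohexan-1-one; 16 3-bromo-1-(trimethylsilyl)prop-1-yne
Product: 18 2,2-dimethyl-6-[3-(trimethylsilyl)prop-2-yn-1-yl]cyclohexan-1-one (racemic), via lithium enolate 17 (not isolated)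
Conditions: LiN(iPr)2, THF, −78 °C; then 16, DMPU, −78 to 0 °C
Reagents that add atoms: none
Why: The ketone can enolize on one side only, so kinetic lithium enolate formation and SN2 alkylation with the propargylic bromide install the three-carbon alkyne arm, the silyl cap blocking acetylenic deprotonation (the new stereocenter is racemic and is destroyed in step 13).

Step 13
Reactants: 18 2,2-dimethyl-6-[3-(trimethylsilyl)prop-2-yn-1-yl]cyclohexan-1-one
Product: 20 6,6-dimethyl-2-[3-(trimethylsilyl)prop-2-yn-1-yl]cyclohex-1-en-1-yl trifluoromethanesulfonate, via lithium enolate 19 (not isolated)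
Conditions: LiN(iPr)2, THF, −78 to 0 °C; then PhNTf2, 0 °C to rt
Reagents that add atoms: N-phenylbis(trifluoromethanesulfonimide), O=S(=O)(N(c1ccccc1)S(=O)(=O)C(F)(F)F)C(F)(F)F
Why: The only α-hydrogen left is the tertiary one, so deprotonation gives the tetrasubstituted enolate, and its O-sulfonylation (enol triflate formation) fixes the position of the future ring-fusion double bond.

Step 14
Reactants: 20 6,6-dimethyl-2-[3-(trimethylsilyl)prop-2-yn-1-yl]cyclohex-1-en-1-yl trifluoromethanesulfonate
Product: 21 [3-(2-ethenyl-3,3-dimethylcyclohex-1-en-1-yl)prop-1-yn-1-yl](trimethyl)silane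
Conditions: Bu3SnCH=CH2, Pd2(dba)3 (cat.), AsPh3, NMP, 50 °C
Reagents that add atoms: tributyl(vinyl)stannane, C=C[Sn](CCCC)(CCCC)CCCC
Why: Stille coupling of hindered 2-alkyl-6,6-dimethylcyclohexenyl triflates with alkenylstannanes under Pd2(dba)3/AsPh3 in NMP is well precedented and installs the vinyl group without affecting the silylalkyne.

Step 15
Reactants: 21 [3-(2-ethenyl-3,3-dimethylcyclohex-1-en-1-yl)prop-1-yn-1-yl](trimethyl)silane
Product: 22 1-ethenyl-6,6-dimethyl-2-(prop-2-yn-1-yl)cyclohex-1-ene
Conditions: K2CO3, MeOH, rt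
Reagents that add atoms: none
Why: Methanolysis of the alkynyl–silicon bond under mild carbonate conditions frees the terminal alkyne without isomerizing the skipped enyne.

Step 16
Reactants: 22 1-ethenyl-6,6-dimethyl-2-(prop-2-yn-1-yl)cyclohex-1-ene; 14 methyl (2S)-2-[(3R,6R)-6-methyl-6-[2-(trifluoromethanesulfonyloxy)ethyl]-1,2-dioxan-3-yl]propanoate
Product: 24 methyl (2S)-2-[(3R,6S)-6-[5-(2-ethenyl-3,3-dimethylcyclohex-1-en-1-yl)pent-3-yn-1-yl]-6-methyl-1,2-dioxan-3-yl]propanoate, via lithium acetylide 23 (not isolated)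
Conditions: 22, n-BuLi, THF, −78 °C; then 14, THF/DMPU, −78 to −30 °C
Reagents that add atoms: none
Why: Deprotonation of the terminal alkyne and SN2 alkylation of the lithium acetylide with the primary triflate at low temperature join the two fragments, displacement of triflate being expected to outrun addition to the methyl ester, enolization and attack on the O–O bond.

Step 17
Reactants: 24 methyl (2S)-2-[(3R,6S)-6-[5-(2-ethenyl-3,3-dimethylcyclohex-1-en-1-yl)pent-3-yn-1-yl]-6-methyl-1,2-dioxan-3-yl]propanoate
Product: 26 methyl (2S)-2-[(3R,6S)-6-[(3Z)-3-(5,5-dimethyl-3,4,5,6,7,8-hexahydronaphthalen-2(1H)-ylidene)propyl]-6-methyl-1,2-dioxan-3-yl]propanoate, via alkylborane 25 (not isolated)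
Conditions: 9-BBN (1.2 equiv), THF, 0 °C to rt; then Pd(PPh3)4 (10 mol %), AcOH (2 equiv), THF (0.005 M), 50 °C
Reagents that add atoms: none
Why: Proposed new method: 9-BBN adds to the only monosubstituted alkene and tags the future ring carbon C3 with boron; zerovalent palladium and AcOH give H–Pd–OAc, which adds syn across the alkyne, and of the two regioisomeric alkenylpalladium acetates only the one with palladium on the ring-side alkyne carbon can reach the boron, because the other would have to close a seven-membered ring containing an (E)-alkene. Acetate-assisted boron-to-palladium transfer within the molecule gives a seven-membered palladacycle of divalent palladium, and C–C reductive elimination closes ring A (formally a 6-exo-dig hydroalkylation of the alkyne) and returns zerovalent palladium. The closest known reaction types are the Pd/AcOH-catalysed syn-hydroarylation of alkynes with organoboronic acids and ring-closing B-alkyl Suzuki–Miyaura couplings of alkenyl halides, with hydropalladation here taking the place of oxidative addition. No stereocenter is formed; the (Z) geometry follows from syn addition of Pd–H and retention at the alkenyl carbon in the reductive elimination, so that the new vinylic hydrogen ends cis to the new ring bond. The step needs chemoselective hydroboration, which rests on 9-BBN reacting with terminal alkenes faster than with internal alkynes, tetrasubstituted alkenes or esters, and it needs ring closure to beat intermolecular coupling, which the fixed boron position and high dilution secure. The redox-neutral medium, free of hydride donors and reducing metals, is chosen to spare the O–O bond.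

Step 18
Reactants: 26 methyl (2S)-2-[(3R,6S)-6-[(3Z)-3-(5,5-dimethyl-3,4,5,6,7,8-hexahydronaphthalen-2(1H)-ylidene)propyl]-6-methyl-1,2-dioxan-3-yl]propanoate
Product: 27 (2S)-2-[(3R,6S)-6-[(3Z)-3-(5,5-dimethyl-3,4,5,6,7,8-hexahydronaphthalen-2(1H)-ylidene)propyl]-6-methyl-1,2-dioxan-3-yl]propanoic acid
Conditions: LiOH, THF/MeOH/H2O, 0 °C to rt; then dilute HCl
Reagents that add atoms: lithium hydroxide, [Li+].[OH-]
Why: Saponification of the methyl ester with LiOH at low temperature, as is usual for 1,2-dioxane propanoates, should free the acid without epimerizing C2 or opening the peroxide ring.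

**Compound list**

1 | geraniol, (2E)-3,7-dimethylocta-2,6-dien-1-ol | CC(C)=CCC/C(C)=C/CO | starting material
2 | [(2S,3S)-3-methyl-3-(4-methylpent-3-en-1-yl)oxiran-2-yl]methanol | OC[C@@H]1O[C@@]1(C)CCC=C(C)C | intermediate
3 | (3S)-3,7-dimethyloct-6-ene-1,3-diol | OCC[C@@](C)(O)CCC=C(C)C | intermediate
4 | lithium (3S)-3,7-dimethyl-1-(tosyloxy)oct-6-en-3-olate (primary tosylate) | [Li+].Cc1ccc(cc1)S(=O)(=O)OCC[C@@](C)([O-])CCC=C(C)C | intermediate (not isolated)
5 | (2S)-2-methyl-2-(4-methylpent-3-en-1-yl)oxetane | CC(C)=CCC[C@@]1(C)CCO1 | intermediate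
6 | 3-[(2S)-2-methyloxetan-2-yl]propanal | O=CCC[C@@]1(C)CCO1 | intermediate
7 | (3R,4S)-3-methyl-6-[(2S)-2-methyloxetan-2-yl]hex-1-en-4-ol | C[C@H](C=C)[C@@H](O)CC[C@@]1(C)CCO1 | intermediate
8 | (3R,4S)-3-methyl-6-[(2S)-2-methyloxetan-2-yl]hex-1-en-4-yl methanesulfonate | C[C@H](C=C)[C@@H](OS(C)(=O)=O)CC[C@@]1(C)CCO1 | intermediate
9 | (3R,4S,7R)-7-hydroperoxy-9-hydroxy-3,7-dimethylnon-1-en-4-yl methanesulfonate | C[C@H](C=C)[C@@H](OS(C)(=O)=O)CC[C@@](C)(OO)CCO | intermediate
10 | 2-[(3R,6R)-6-[(2R)-but-3-en-2-yl]-3-methyl-1,2-dioxan-3-yl]ethan-1-ol | C[C@H](C=C)[C@H]1CC[C@](C)(CCO)OO1 | intermediate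
11 | (2S)-2-[(3R,6R)-6-(2-hydroxyethyl)-6-methyl-1,2-dioxan-3-yl]propanal | C[C@H](C=O)[C@H]1CC[C@](C)(CCO)OO1 | intermediate (not isolated)
12 | (2S)-2-[(3R,6R)-6-(2-hydroxyethyl)-6-methyl-1,2-dioxan-3-yl]propanoic acid | C[C@H](C(=O)O)[C@H]1CC[C@](C)(CCO)OO1 | intermediate
13 | methyl (2S)-2-[(3R,6R)-6-(2-hydroxyethyl)-6-methyl-1,2-dioxan-3-yl]propanoate | C[C@H](C(=O)OC)[C@H]1CC[C@](C)(CCO)OO1 | intermediate
14 | methyl (2S)-2-[(3R,6R)-6-methyl-6-[2-(trifluoromethanesulfonyloxy)ethyl]-1,2-dioxan-3-yl]propanoate | C[C@H](C(=O)OC)[C@H]1CC[C@](C)(CCOS(=O)(=O)C(F)(F)F)OO1 | intermediate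
15 | 2,2-dimethylcyclohexan-1-one | CC1(C)CCCCC1=O | starting material
16 | 3-bromo-1-(trimethylsilyl)prop-1-yne | C[Si](C)(C)C#CCBr | starting material
17 | lithium 6,6-dimethylcyclohex-1-en-1-olate | [Li+].[O-]C1=CCCCC1(C)C | intermediate (not isolated)
18 | 2,2-dimethyl-6-[3-(trimethylsilyl)prop-2-yn-1-yl]cyclohexan-1-one (racemic) | CC1(C)CCCC(CC#C[Si](C)(C)C)C1=O | intermediate
19 | lithium 6,6-dimethyl-2-[3-(trimethylsilyl)prop-2-yn-1-yl]cyclohex-1-en-1-olate | [Li+].[O-]C1=C(CC#C[Si](C)(C)C)CCCC1(C)C | intermediate (not isolated)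
20 | 6,6-dimethyl-2-[3-(trimethylsilyl)prop-2-yn-1-yl]cyclohex-1-en-1-yl trifluoromethanesulfonate | CC1(C)CCCC(CC#C[Si](C)(C)C)=C1OS(=O)(=O)C(F)(F)F | intermediate
21 | [3-(2-ethenyl-3,3-dimethylcyclohex-1-en-1-yl)prop-1-yn-1-yl](trimethyl)silane | CC1(C)CCCC(CC#C[Si](C)(C)C)=C1C=C | intermediate
22 | 1-ethenyl-6,6-dimethyl-2-(prop-2-yn-1-yl)cyclohex-1-ene | CC1(C)CCCC(CC#C)=C1C=C | intermediate
23 | lithium 3-(2-ethenyl-3,3-dimethylcyclohex-1-en-1-yl)prop-1-yn-1-ide | [Li+].[C-]#CCC1=C(C=C)C(C)(C)CCC1 | intermediate (not isolated)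
24 | methyl (2S)-2-[(3R,6S)-6-[5-(2-ethenyl-3,3-dimethylcyclohex-1-en-1-yl)pent-3-yn-1-yl]-6-methyl-1,2-dioxan-3-yl]propanoate | C[C@H](C(=O)OC)[C@H]1CC[C@](C)(CCC#CCC2=C(C=C)C(C)(C)CCC2)OO1 | intermediate
25 | methyl (2S)-2-[(3R,6S)-6-[5-{2-[2-(9-borabicyclo[3.3.1]nonan-9-yl)ethyl]-3,3-dimethylcyclohex-1-en-1-yl}pent-3-yn-1-yl]-6-methyl-1,2-dioxan-3-yl]propanoate | C[C@H](C(=O)OC)[C@H]1CC[C@](C)(CCC#CCC2=C(CCB3C4CCCC3CCC4)C(C)(C)CCC2)OO1 | intermediate (not isolated)
26 | methyl (2S)-2-[(3R,6S)-6-[(3Z)-3-(5,5-dimethyl-3,4,5,6,7,8-hexahydronaphthalen-2(1H)-ylidene)propyl]-6-methyl-1,2-dioxan-3-yl]propanoate | C[C@H](C(=O)OC)[C@H]1CC[C@](C)(CC/C=C2/CCC3=C(CCCC3(C)C)C2)OO1 | intermediate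
27 | (2S)-2-[(3R,6S)-6-[(3Z)-3-(5,5-dimethyl-3,4,5,6,7,8-hexahydronaphthalen-2(1H)-ylidene)propyl]-6-methyl-1,2-dioxan-3-yl]propanoic acid | C[C@H](C(=O)O)[C@H]1CC[C@](C)(CC/C=C2/CCC3=C(CCCC3(C)C)C2)OO1 | target

**Step count**

Total steps: 18. Longest linear sequence: 14 (steps 1–11, then 16–18).

**Steps most likely to fail**

Step 17. Boron-to-palladium transfer may be too slow, so that the alkenylpalladium acetate is protonated and the alkyne is only semi-reduced; the O–O bond may also be cleaved by zerovalent palladium. The fallback moves the ring closure to a classical ring-closing B-alkyl Suzuki–Miyaura coupling of a preformed alkenyl iodide. It sets out from 24. PdCl2(PPh3)2-catalysed syn-hydrostannation (Bu3SnH, THF, 0 °C) is expected to give both regioisomeric alkenylstannanes, from which the isomer with tin on the ring-side carbon, methyl (2S)-2-[(3R,6S)-6-[(3E)-5-(2-ethenyl-3,3-dimethylcyclohex-1-en-1-yl)-4-(tributylstannyl)pent-3-en-1-yl]-6-methyl-1,2-dioxan-3-yl]propanoate F1, is separated. Iododestannylation with retention (I2, CH2Cl2, 0 °C) gives methyl (2S)-2-[(3R,6S)-6-[(3E)-5-(2-ethenyl-3,3-dimethylcyclohex-1-en-1-yl)-4-iodopent-3-en-1-yl]-6-methyl-1,2-dioxan-3-yl]propanoate F2. Hydroboration of the vinyl group with 9-BBN gives methyl (2S)-2-[(3R,6S)-6-[(3E)-5-{2-[2-(9-borabicyclo[3.3.1]nonan-9-yl)ethyl]-3,3-dimethylcyclohex-1-en-1-yl}-4-iodopent-3-en-1-yl]-6-methyl-1,2-dioxan-3-yl]propanoate F3, which is not isolated. PdCl2(dppf), AsPh3 and Cs2CO3 in DMF/THF/H2O at room temperature under dilution then close ring A with retention at the alkenyl carbon, and the fallback comes back to the route at 26.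

Step 16. The lithium acetylide may act as a base toward the ester (enolization followed by β-elimination of the peroxide) or attack the O–O bond or the ester carbonyl, and the triflate may eliminate. The fallback replaces the stoichiometric organolithium displacement by a catalytic palladium/copper coupling under carbonate base. It sets out from 13. I2, PPh3 and imidazole in CH2Cl2 give methyl (2S)-2-[(3R,6R)-6-(2-iodoethyl)-6-methyl-1,2-dioxan-3-yl]propanoate F4. Alkyl Sonogashira coupling of this iodide with 22 ([Pd(C3H5)Cl]2, 1,3-bis(1-adamantyl)imidazolium chloride, CuI, Cs2CO3, DMF/Et2O, 45 °C) comes back to the route at 24.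

Step 7. The activated oxetane may ionize to a free tertiary cation, with partial loss of configuration at the quaternary carbon, elimination to alkenes or capture by adventitious water. The fallback reverses the order of the two C–O bond formations, so that the tertiary C–O bond is made intramolecularly. It sets out from 8. SN2 perhydrolysis of the secondary mesylate with inversion (H2O2, KOH, MeOH/H2O, 0 °C to rt) gives (2S)-2-[(3R,4R)-3-hydroperoxy-4-methylhex-5-en-1-yl]-2-methyloxetane F5. Me3SiOTf (cat.) in CH2Cl2 at −78 °C then lets the hydroperoxide open the oxetane at the tertiary carbon in a 6-exo fashion with inversion, and the fallback comes back to the route at 10.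

**Further compounds**

F1 | step 17 | methyl (2S)-2-[(3R,6S)-6-[(3E)-5-(2-ethenyl-3,3-dimethylcyclohex-1-en-1-yl)-4-(tributylstannyl)pent-3-en-1-yl]-6-methyl-1,2-dioxan-3-yl]propanoate | C[C@H](C(=O)OC)[C@H]1CC[C@](C)(CC/C=C(\CC2=C(C=C)C(C)(C)CCC2)[Sn](CCCC)(CCCC)CCCC)OO1
F2 | step 17 | methyl (2S)-2-[(3R,6S)-6-[(3E)-5-(2-ethenyl-3,3-dimethylcyclohex-1-en-1-yl)-4-iodopent-3-en-1-yl]-6-methyl-1,2-dioxan-3-yl]propanoate | C[C@H](C(=O)OC)[C@H]1CC[C@](C)(CC/C=C(\CC2=C(C=C)C(C)(C)CCC2)I)OO1
F3 | step 17 | methyl (2S)-2-[(3R,6S)-6-[(3E)-5-{2-[2-(9-borabicyclo[3.3.1]nonan-9-yl)ethyl]-3,3-dimethylcyclohex-1-en-1-yl}-4-iodopent-3-en-1-yl]-6-methyl-1,2-dioxan-3-yl]propanoate | C[C@H](C(=O)OC)[C@H]1CC[C@](C)(CC/C=C(\CC2=C(CCB3C4CCCC3CCC4)C(C)(C)CCC2)I)OO1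
F4 | step 16 | methyl (2S)-2-[(3R,6R)-6-(2-iodoethyl)-6-methyl-1,2-dioxan-3-yl]propanoate | C[C@H](C(=O)OC)[C@H]1CC[C@](C)(CCI)OO1
F5 | step 7 | (2S)-2-[(3R,4R)-3-hydroperoxy-4-methylhex-5-en-1-yl]-2-methyloxetane | C[C@H](C=C)[C@H](OO)CC[C@@]1(C)CCO1
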